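**Retrosynthetic overview**

1. The target is (2E,6E)-9-[(2R)-6-hydroxy-2,8-dimethylchroman-2-yl]-2,6-dimethylnona-2,6-dienoic acid. The last operations are ester/pivalate hydrolysis and installation of the C6 methyl on a (6Z)-enol nonaflate made from a C6 ketone.
2. Key disconnection: the chain C8–C9 bond (the CH2–CH2 unit next to chroman C2) together with O1–C2 of the dihydropyran ring. One Pd(II) domino oxypalladation/Heck reaction joins an achiral 2-(3-methylbut-3-enyl)phenol with a vinyl ketone that carries chain atoms C1–C8.
3. Enabling feature: C2 of the dihydropyran ring is fully substituted (O1, C3, CH3, C9). The Pd–C9 alkyl created by ring closure therefore has no β-hydrogen and lives long enough to insert the vinyl ketone. The C6 ketone is the activating group for that insertion and is afterwards turned into the methyl-bearing alkene carbon.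
4. Fragments: the phenol comes from methylhydroquinone (acylation, bromination, Negishi coupling); the vinyl ketone comes from pent-4-enal (Wittig, ozonolysis, vinyl Grignard, oxidation).
5. Ring order: the arene is bought; the dihydropyran ring is the only ring formed (step 8).

Key step: step 8

Remark (assumption): the (S,S)-BOXAX ligand is assumed to induce at C2 the same sense as in the known 2-methyl-2-alkylchroman series; if the sense proves opposite, the (R,R)-ligand is used.

**Route**

Step 1
Reactants: 1 2-methylbenzene-1,4-diol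
Product: 2 4-hydroxy-3-methylphenyl pivalate
Conditions: PivCl (1.0 equiv), pyridine, CH2Cl2, −20 °C to 0 °C
Reagents that add atoms: pivaloyl chloride, CC(C)(C)C(=O)Cl
Why: Regioselective O-acylation: the bulky acid chloride should esterify the 4-hydroxyl, which has no ortho substituent, in preference to the 1-hydroxyl flanked by the methyl group, and the minor regioisomer and diester are removed by chromatography.

Step 2
Reactants: 2 4-hydroxy-3-methylphenyl pivalate
Product: 3 3-bromo-4-hydroxy-5-methylphenyl pivalate
Conditions: NBS (1.0 equiv), MeCN, 0 °C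
Reagents that add atoms: N-bromosuccinimide, O=C1CCC(=O)N1Br
Why: Electrophilic aromatic bromination directed ortho to the free hydroxyl, whose para position is blocked and whose other ortho position carries the methyl group, while the acyloxy group is only a weak director.

Step 3
Reactants: 3 3-bromo-4-hydroxy-5-methylphenyl pivalate; 4 4-bromo-2-methylbut-1-ene
Product: 6 4-hydroxy-3-methyl-5-(3-methylbut-3-en-1-yl)phenyl pivalate, via alkylzinc bromide 5 (not isolated)
Conditions: 4, Zn dust, LiCl, THF, 40 °C; then 3, Pd(OAc)2 (2 mol%), SPhos (4 mol%), THF, rt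
Reagents that add atoms: none
Why: LiCl-mediated zinc insertion followed by Negishi sp2–sp3 cross-coupling, in which the Pd/SPhos catalyst should couple the alkylzinc faster than the phenol protonates it and faster than β-hydride elimination, the aryl pivalate being inert to organozinc reagents.

Step 4
Reactants: 7 pent-4-enal; 8 methyl 2-(triphenyl-λ5-phosphanylidene)propanoate
Product: 9 methyl (2E)-2-methylhepta-2,6-dienoate
Conditions: CH2Cl2, rt
Reagents that add atoms: none
Why: Wittig olefination with a stabilised ylide, which should give the (E)-2-methyl-2-enoate with high selectivity.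

Step 5
Reactants: 9 methyl (2E)-2-methylhepta-2,6-dienoate
Product: 11 methyl (2E)-2-methyl-6-oxohex-2-enoate, via ozonide 10 (not isolated)
Conditions: O3, CH2Cl2, −78 °C (Sudan III end point); then Me2S, −78 °C to rt
Reagents that add atoms: ozone, [O-][O+]=O
Why: Ozonolysis with reductive work-up, selective for the electron-richer monosubstituted alkene over the conjugated trisubstituted enoate when ozone is dosed to a dye end point.

Step 6
Reactants: 11 methyl (2E)-2-methyl-6-oxohex-2-enoate
Product: 12 methyl (2E)-6-hydroxy-2-methylocta-2,7-dienoate (racemic)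
Conditions: CH2=CHMgBr (1.05 equiv), THF, −78 °C; then H2O
Reagents that add atoms: vinylmagnesium bromide, C=C[Mg]Br
Why: Grignard 1,2-addition to the aldehyde, much faster at −78 °C than attack on the hindered conjugated ester; the new carbinol center is formed as a racemate and is destroyed in step 7.

Step 7
Reactants: 12 methyl (2E)-6-hydroxy-2-methylocta-2,7-dienoate
Product: 13 methyl (2E)-2-methyl-6-oxoocta-2,7-dienoate
Conditions: DMP (triacetoxyperiodinane), NaHCO3, CH2Cl2, 0 °C to rt
Reagents that add atoms: none
Why: Oxidation of the allylic alcohol to the vinyl ketone with a hypervalent iodine reagent under buffered conditions that should leave the enoate and the sensitive enone untouched; 13 is used at once.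

Step 8
Reactants: 6 4-hydroxy-3-methyl-5-(3-methylbut-3-en-1-yl)phenyl pivalate; 13 methyl (2E)-2-methyl-6-oxoocta-2,7-dienoate
Product: 15 methyl (2E,7E)-9-[(2S)-2,8-dimethyl-6-(pivaloyloxy)chroman-2-yl]-2-methyl-6-oxonona-2,7-dienoate, via alkylpalladium species 14 (not isolated)
Conditions: Pd(OCOCF3)2 (10 mol%), (S,S)-Bn-BOXAX (40 mol%), p-benzoquinone (4 equiv), 13 (3–5 equiv), CH2Cl2, rt, 3–4 d
Reagents that add atoms: none
Why: Pd(II) bound to the bis(oxazoline)–binaphthyl ligand activates the 1,1-disubstituted alkene and the phenol oxygen adds to its substituted carbon (Wacker-type oxypalladation), closing the dihydropyran ring in the 6-exo-trig mode and giving alkylpalladium 14. Because C2 carries no hydrogen, 14 cannot undergo β-hydride elimination and should survive to carbopalladate the unsubstituted vinyl terminus of 13, forming the CH2–CH2 bond of the target at the alkene oxidation level; β-hydride elimination then releases the (E)-enone and benzoquinone returns Pd(0) to Pd(II). The closest known reaction type is the enantioselective domino Wacker–Heck cyclisation of 2-(3-methylbut-3-enyl)phenols with vinyl ketones and acrylates, used for 2-methyl-2-alkylchromans. The C2 stereocenter is set by catalyst control: the C2-symmetric ligand selects the alkene face in the oxypalladation, and the quaternary center cannot epimerise afterwards. The step needs Markovnikov 6-exo closure, secured by the tether length and the 1,1-disubstitution, and chemoselective insertion into the ketone-activated monosubstituted vinyl group of 13 rather than its trisubstituted enoate, secured by substitution pattern and the excess of 13.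

Step 9
Reactants: 15 methyl (2E,7E)-9-[(2S)-2,8-dimethyl-6-(pivaloyloxy)chroman-2-yl]-2-methyl-6-oxonona-2,7-dienoate
Product: 16 methyl (2E,6Z)-9-[(2R)-2,8-dimethyl-6-(pivaloyloxy)chroman-2-yl]-2-methyl-6-[(triethylsilyl)oxy]nona-2,6-dienoate
Conditions: Et3SiH (1.2 equiv), RhCl(PPh3)3 (1 mol%), toluene, 50 °C
Reagents that add atoms: triethylsilane, CC[SiH](CC)CC
Why: Rh-catalysed 1,4-hydrosilylation of the enone, which delivers hydride to C8 and silicon to oxygen through the metal-bound s-cis enone and should therefore give the (6Z)-enol silane, while the trisubstituted enoate and the aryl ester are far less reactive; no stereocenter is touched, and the change of the C2 descriptor from S to R reflects only the CIP ranking once C8 is saturated.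

Step 10
Reactants: 16 methyl (2E,6Z)-9-[(2R)-2,8-dimethyl-6-(pivaloyloxy)chroman-2-yl]-2-methyl-6-[(triethylsilyl)oxy]nona-2,6-dienoate
Product: 17 methyl (2E,6Z)-9-[(2R)-2,8-dimethyl-6-(pivaloyloxy)chroman-2-yl]-2-methyl-6-{[(nonafluorobutyl)sulfonyl]oxy}nona-2,6-dienoate
Conditions: C4F9SO2F (1.3 equiv), Bu4N+ Ph3SiF2− (5 mol%), THF, 0 °C to rt
Reagents that add atoms: nonafluorobutane-1-sulfonyl fluoride, FC(F)(F)C(F)(F)C(F)(F)C(F)(F)S(F)(=O)=O
Why: Fluoride-catalysed conversion of a silyl enol ether into an alkenyl nonaflate: the transient enolate is sulfonylated on oxygen faster than it can equilibrate, so regiochemistry and Z-geometry should be retained, and only a catalytic amount of fluoride meets the aryl pivalate.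

Step 11
Reactants: 17 methyl (2E,6Z)-9-[(2R)-2,8-dimethyl-6-(pivaloyloxy)chroman-2-yl]-2-methyl-6-{[(nonafluorobutyl)sulfonyl]oxy}nona-2,6-dienoate
Product: 18 methyl (2E,6E)-9-[(2R)-2,8-dimethyl-6-(pivaloyloxy)chroman-2-yl]-2,6-dimethylnona-2,6-dienoate
Conditions: MeZnCl (2 equiv), Pd(PPh3)4 (5 mol%), THF, 50 °C
Reagents that add atoms: methylzinc chloride, C[Zn]Cl
Why: Negishi coupling of the alkenyl sulfonate with methylzinc chloride, stereoretentive in oxidative addition and reductive elimination, so the (6Z)-nonaflate should give the (6E)-methyl alkene; both esters tolerate the organozinc.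

Step 12
Reactants: 18 methyl (2E,6E)-9-[(2R)-2,8-dimethyl-6-(pivaloyloxy)chroman-2-yl]-2,6-dimethylnona-2,6-dienoate
Product: 19 (2E,6E)-9-[(2R)-6-hydroxy-2,8-dimethylchroman-2-yl]-2,6-dimethylnona-2,6-dienoic acid
Conditions: LiOH (aq, excess), THF/MeOH, degassed, argon, 45 °C; then 1 M HCl
Reagents that add atoms: lithium hydroxide, [Li+].[OH-]
Why: Saponification of the methyl enoate and the aryl pivalate in one operation under oxygen-free conditions (the free 6-hydroxychroman is air-sensitive in base), followed by acidification; no stereocenter or alkene is affected.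

**Compound list**

1 | 2-methylbenzene-1,4-diol | Cc1cc(O)ccc1O | starting material
2 | 4-hydroxy-3-methylphenyl pivalate | CC(C)(C)C(=O)Oc1ccc(O)c(C)c1 | intermediate
3 | 3-bromo-4-hydroxy-5-methylphenyl pivalate | CC(C)(C)C(=O)Oc1cc(C)c(O)c(Br)c1 | intermediate
4 | 4-bromo-2-methylbut-1-ene | C=C(C)CCBr | starting material
5 | (3-methylbut-3-en-1-yl)zinc bromide | C=C(C)CC[Zn]Br | intermediate (not isolated)
6 | 4-hydroxy-3-methyl-5-(3-methylbut-3-en-1-yl)phenyl pivalate | CC(C)(C)C(=O)Oc1cc(C)c(O)c(CCC(C)=C)c1 | intermediate
7 | pent-4-enal | C=CCCC=O | starting material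
8 | methyl 2-(triphenyl-λ5-phosphanylidene)propanoate | COC(=O)C(C)=P(c1ccccc1)(c1ccccc1)c1ccccc1 | starting material
9 | methyl (2E)-2-methylhepta-2,6-dienoate | C=CCC/C=C(\C)C(=O)OC | intermediate
10 | methyl (2E)-2-methyl-5-(1,2,4-trioxolan-3-yl)pent-2-enoate | COC(=O)/C(C)=C/CCC1OCOO1 | intermediate (not isolated)
11 | methyl (2E)-2-methyl-6-oxohex-2-enoate | O=CCC/C=C(\C)C(=O)OC | intermediate
12 | methyl (2E)-6-hydroxy-2-methylocta-2,7-dienoate (racemic) | C=CC(O)CC/C=C(\C)C(=O)OC | intermediate
13 | methyl (2E)-2-methyl-6-oxoocta-2,7-dienoate | C=CC(=O)CC/C=C(\C)C(=O)OC | intermediate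
14 | {[(2S)-2,8-dimethyl-6-(pivaloyloxy)chroman-2-yl]methyl}palladium(II) trifluoroacetate (ligand omitted) | FC(F)(F)C(=O)O[Pd]C[C@]1(C)CCc2cc(OC(=O)C(C)(C)C)cc(C)c2O1 | intermediate (not isolated)
15 | methyl (2E,7E)-9-[(2S)-2,8-dimethyl-6-(pivaloyloxy)chroman-2-yl]-2-methyl-6-oxonona-2,7-dienoate | COC(=O)/C(C)=C/CCC(=O)/C=C/C[C@]1(C)CCc2cc(OC(=O)C(C)(C)C)cc(C)c2O1 | intermediate
16 | methyl (2E,6Z)-9-[(2R)-2,8-dimethyl-6-(pivaloyloxy)chroman-2-yl]-2-methyl-6-[(triethylsilyl)oxy]nona-2,6-dienoate | COC(=O)/C(C)=C/CC/C(O[Si](CC)(CC)CC)=C/CC[C@]1(C)CCc2cc(OC(=O)C(C)(C)C)cc(C)c2O1 | intermediate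
17 | methyl (2E,6Z)-9-[(2R)-2,8-dimethyl-6-(pivaloyloxy)chroman-2-yl]-2-methyl-6-{[(nonafluorobutyl)sulfonyl]oxy}nona-2,6-dienoate | COC(=O)/C(C)=C/CC/C(OS(=O)(=O)C(F)(F)C(F)(F)C(F)(F)C(F)(F)F)=C/CC[C@]1(C)CCc2cc(OC(=O)C(C)(C)C)cc(C)c2O1 | intermediate
18 | methyl (2E,6E)-9-[(2R)-2,8-dimethyl-6-(pivaloyloxy)chroman-2-yl]-2,6-dimethylnona-2,6-dienoate | COC(=O)/C(C)=C/CC/C(C)=C/CC[C@]1(C)CCc2cc(OC(=O)C(C)(C)C)cc(C)c2O1 | intermediate
19 | (2E,6E)-9-[(2R)-6-hydroxy-2,8-dimethylchroman-2-yl]-2,6-dimethylnona-2,6-dienoic acid | C/C(=C\CC[C@]1(C)CCc2cc(O)cc(C)c2O1)CC/C=C(\C)C(=O)O | target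

**Step count**

Total: 12 steps. Longest linear sequence: 9 steps (steps 4–12).

**Steps most likely to fail, with fallbacks**

Step 8. What may go wrong: interception of the neopentyl-type alkylpalladium species by the polymerisation-prone, doubly functionalised vinyl ketone 13 may be slower than catalyst decay, so the cyclised intermediate is lost before the C–C bond forms. Fallback: it sets out from 6. The same oxypalladation is terminated with but-3-en-2-one, the simplest vinyl ketone, under otherwise identical conditions, to give (3E)-5-[(2S)-2,8-dimethyl-6-(pivaloyloxy)chroman-2-yl]pent-3-en-2-one F1. Kinetic deprotonation of the methyl group (LDA, THF, −78 °C) and alkylation of the cross-conjugated enolate with methyl (2E)-4-bromo-2-methylbut-2-enoate then forms the C4–C5 bond of the chain and comes back to the route at 15. The chain is thus attached by an enolate alkylation instead of the Heck termination.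

Step 9. What may go wrong: hydride transfer through the open s-trans conformer, or competing 1,2-hydrosilylation, may erode the Z-geometry of the enol silane and with it the 6E-geometry of the chain. Fallback: the geometry is set with the opposite enolate and the other carbon substituent is coupled. It sets out from 6 and passes through F1, made as described for step 8. L-Selectride (THF, −78 °C) adds hydride to the s-trans conformer that should dominate for this (E)-methyl enone, giving the enolate with oxygen trans to the chain CH2. PhNTf2 traps it as (2E)-5-[(2R)-2,8-dimethyl-6-(pivaloyloxy)chroman-2-yl]pent-2-en-2-yl trifluoromethanesulfonate F2. Stereoretentive Negishi sp2–sp3 coupling (Pd(OAc)2, SPhos, THF) with [(3E)-5-methoxy-4-methyl-5-oxopent-3-en-1-yl]zinc iodide F3, made by zinc insertion into methyl (2E)-5-iodo-2-methylpent-2-enoate, comes back to the route at 18; steps 9–11 are bypassed.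

Step 3. What may go wrong: protonolysis of the alkylzinc by the free ortho-hydroxyl, and β-hydride elimination with chain-walking in the alkylpalladium intermediate, may outrun the coupling. Fallback: the side chain is built from a carbonyl group instead of by aryl–alkyl cross-coupling. It sets out from 2 (step 2 is then not needed). Magnesium-mediated ortho-formylation (MgCl2, Et3N, paraformaldehyde, MeCN, reflux) gives 3-formyl-4-hydroxy-5-methylphenyl pivalate F4. Wittig reaction with 1-(triphenylphosphoranylidene)propan-2-one (toluene, 80 °C) gives 4-hydroxy-3-methyl-5-[(1E)-3-oxobut-1-en-1-yl]phenyl pivalate F5. Hydrogenation of the C=C bond (H2, Pd/C, EtOAc) gives 4-hydroxy-3-methyl-5-(3-oxobutyl)phenyl pivalate F6. Wittig methylenation (Ph3P=CH2, 2.2 equiv, THF) comes back to the route at 6.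

**Further compounds**

F1 | step 8 | (3E)-5-[(2S)-2,8-dimethyl-6-(pivaloyloxy)chroman-2-yl]pent-3-en-2-one | CC(=O)/C=C/C[C@]1(C)CCc2cc(OC(=O)C(C)(C)C)cc(C)c2O1
F2 | step 9 | (2E)-5-[(2R)-2,8-dimethyl-6-(pivaloyloxy)chroman-2-yl]pent-2-en-2-yl trifluoromethanesulfonate | C/C(=C\CC[C@]1(C)CCc2cc(OC(=O)C(C)(C)C)cc(C)c2O1)OS(=O)(=O)C(F)(F)F
F3 | step 9 | [(3E)-5-methoxy-4-methyl-5-oxopent-3-en-1-yl]zinc iodide | COC(=O)/C(C)=C/CC[Zn]I
F4 | step 3 | 3-formyl-4-hydroxy-5-methylphenyl pivalate | CC(C)(C)C(=O)Oc1cc(C)c(O)c(C=O)c1
F5 | step 3 | 4-hydroxy-3-methyl-5-[(1E)-3-oxobut-1-en-1-yl]phenyl pivalate | CC(=O)/C=C/c1cc(OC(=O)C(C)(C)C)cc(C)c1O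
F6 | step 3 | 4-hydroxy-3-methyl-5-(3-oxobutyl)phenyl pivalate | CC(=O)CCc1cc(OC(=O)C(C)(C)C)cc(C)c1O
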